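## Analysis of the target

Target 36 is a longipinane-type tricycle: a cyclohex-2-enone (C1 ketone, C2=C3 with a methyl on C3, then C4, C10, C11), a cyclobutane (C4–C5–C11–C10) and a cycloheptane (C4–C5–C6–C7–C8–C9–C10). It is a bicyclo[3.1.1]heptenone whose two one-carbon bridges C5 and C10 are tied together by the chain C6–C9. There are six stereocentres, (4R,5S,6S,7R,10R,11R). C4, C5, C10 and C11 belong to the cage and are locked to one another once the sense at C10 and the cis relation of C5 (on C4) to C9 (on C10) are fixed, whereas C6 (quaternary, methyl and CH2O-angelate) and C7 (acetoxy, cis to the C6 methyl) lie on the bridge and must be related to the cage separately. The sensitive groups are the (Z)-2-methylbut-2-enoate, which isomerises to the (E) ester, the pair of different esters on a 1,3-diol, which can migrate, and the cyclobutane next to the enone, which tolerates neither strong acid nor forcing base. The difficulty lies in two quaternary carbons (C6 and C10), one of them flanking the cyclobutane carbon C5, in the four-membered ring itself, and in carrying the C6/C7 configuration across a symmetric-looking cage. The strategy rests on the six-membered ring C1–C2–C3–C4–C10–C11: C10 and C4 are neighbours, the C10 methyl is trans to C5 and C9 is cis to C5, which is the pattern left by 1,4-addition of methyl to a 3-alkenylcyclohexenone followed by capture of the enolate at C4 by an aldehyde carbon C5. If that aldehyde already carries C6, C7 and C8 with both stereocentres, one operation assembles every skeletal carbon except the C3 methyl and leaves two alkenes placed for closure of the seven-membered ring.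

## Retrosynthetic reasoning

**Esters.** Both acyl groups are removed first: 36 goes back to mono-ester 35, and 35 to diol 32 and angelic acid 33. They are introduced last because the (Z)-enoate would not survive the organometallic, enolate and oxidation steps. The primary oxygen is acylated before the hindered C7 oxygen. Diol 32 comes from acetonide 31, in which one group protects O7 and the C6 CH2O arm.

**Cyclobutane (C5–C11).** In 31 the C5–C11 bond is cut, giving mesylate 29. This is the one cage bond an enolate can make, because C11 is the α' carbon of the C1 ketone. The forward step needs the kinetic enolate 30 and a leaving group at C5 whose configuration becomes 5S on inversion. The gain is that the strained ring is the last C–C bond formed, on a substrate that already holds every carbon.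

**Carbonyl transposition (C3 to C1) and the C3 methyl.** Mesylate 29 comes from alcohol 28 and silyl ether 27. Enone 27 is traced through tertiary allylic alcohol 26 to enone 24 and methyllithium 25, and 24 to saturated ketone 22 by way of 23. The aldol needs the carbonyl at C3 and the cyclobutane closure needs it at C1. 1,2-Addition of 25 followed by an oxidative 1,3-shift moves the oxygen and leaves the methyl on C3. The C5 oxygen stays silylated through this stretch (from 20 on), because a sulfonate β to the C3 ketone would eliminate and a free alcohol would be oxidised.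

**Seven-membered ring (C8=C9).** Ketone 22 goes back to cycloheptene 21 and this to diene 20 by cutting C8=C9. It is the only bond of the bridge that joins two unsubstituted carbons, so cutting it frees two vinyl groups, one on C10 and one on C7, and the two halves become independent. The forward metathesis loses the two terminal methylene groups.

**Key disconnection (C10–CH3 and C4–C5).** Silyl ether 20 comes from aldol 19, and 19 is cut into dienone 4, methylmagnesium bromide 17 and aldehyde 16. Cutting here separates a flat, achiral six-carbon ring from a small fragment that carries C6 and C7. The forward reaction has to add methyl 1,4 (not 1,6) to one face of 4 and then join C4 of enolate 18 to the aldehyde carbon trans to the new methyl, as the anti aldol.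

**Aldehyde 16 (C5–C6, then C6–C7).** Aldehyde 16 is traced through alcohol 15, benzyl ether 14 and diol 13 to ester 12, and 12 to hydroxy ester 9 and benzyl chloromethyl ether 10. In the dianion alkylation the incoming carbon ends anti to the C7 oxygen. The carbon from 10 therefore has to become C5, and the ester carbon of 12 has to become the C6 CH2O arm; carrying the ester carbon through to the aldehyde instead would give the C6 epimer. Ester 9 comes from imide 8, and 8 from propionyl imide 5 and acrolein 6 by an aldol that sets C7.

**Dienone 4.** Dienone 4 comes from 3-ethoxycyclohexenone 1 and vinylmagnesium bromide 2 by 1,2-addition and hydrolytic carbonyl transposition.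

## Alternatives that were turned down

**Alternative 1:** The disconnection is the C5–C6 bond together with the ring size. Cycloheptanone A2 (6-hydroxymethyl-longipin-2-ene-1,7-dione) is traced back to epoxy alcohol A1, in which C5 is still bonded to the carbinol carbon C7 of a six-membered ring and C6 sits outside the ring as a 2-methyloxirane.
- Forward key step: a Lewis acid opens the oxirane of A1 at its tertiary carbon C6, the cyclobutyl carbon C5 shifts from C7 to C6 anti to the departing oxygen, C7 becomes the ketone, the ring grows from six to seven members and the CH2OH arm is released, giving A2.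
- For it: the most hindered bridge bond and the quaternary centre C6 are made in one stereospecific intramolecular step, with the C6 configuration read from the oxirane, and both bridge oxygens appear at once.
- Against it: A1 already contains the complete cyclobutane cage, so the hardest part must be built first on a nor-skeleton that is no simpler than 31. At C7 two carbons (C5 and C8) can migrate; the cyclobutyl carbon is the poorer migrator, and its shift develops positive charge next to the strained ring. A2 is a β-hydroxy ketone with a quaternary α-carbon and can lose its CH2OH arm by retro-aldol cleavage. C7 must afterwards be reduced beside the C1 enone, with a facial outcome set by the cage and not by design.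
- Comparison: on setting C6 late and stereospecifically on the finished cage, this alternative is as strong as or stronger than the chosen route. The chosen route offers C6 and C7 as a pair made in an acyclic fragment (12) under reliable substrate control, no late reduction at C7, no cationic step beside the cyclobutane, and a convergent assembly from 4, 17 and 16.

**Alternative 2:** The disconnection is C3–C4. The cis-fused enedione A4 is traced back to the achiral 4-methylcyclohexa-2,5-dienone A3, which carries a four-carbon aldehyde chain on its quaternary carbon.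
- Forward key step: a chiral carbene catalyst turns the aldehyde carbon of A3 (future C3) into an acyl anion equivalent that adds to one of the two enantiotopic β-carbons (future C4), closing the ring C3–C2–C1–C11–C10–C4 and giving A4.
- For it: one catalytic step sets C10 and C4 from an achiral substrate, and the cis relation of the C4 substituent to C10 is enforced by the ring fusion. On this point it is stronger than the chosen route, where the relation of C5 to C9 depends on face selection at enolate 18, flanked by a methyl and a vinyl group.
- Against it: the second ring of A4 is six-membered and holds only four carbons of the future bridge. A regioselective one-carbon ring expansion, the quaternary C6 with two different one-carbon arms and the C7 oxygen all have to be introduced stepwise, with configurations set by reagent approach to a flexible cis-fused bicycle. The key step forms one C–C bond and two stereocentres; everything else is still ahead.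
- Comparison: in exchange for the less secure C4 selectivity, the chosen key step joins all skeletal carbons but one, with C6 and C7 already correct, and the seven-membered ring closes by metathesis without ring expansion.

**Alternative 3:** The disconnection is the C4–C10 bond of the cyclobutane, as a ring contraction. Ester A6 (methyl 7-(benzyloxymethyl)-2-methylbicyclo[3.1.1]hept-2-ene-6-carboxylate) is traced back to the bicyclo[3.2.1]octenone diazoketone A5.
- Forward key step: irradiation of A5 expels the diazo nitrogen, C4 migrates from the carbonyl carbon to the carbene carbon (future C10), and the ketene is captured by the alcoholic solvent as the methyl ester A6.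
- For it: the cyclobutane arises in an irreversible photochemical step that is indifferent to the strain it creates. This is stronger than the chosen route, whose four-membered ring depends on a displacement at a neopentyl-type carbon (step 18). A6 also carries the C2=C3 methyl alkene.
- Against it: A6 lacks C7, C8 and the methyl groups of C6 and C10. Both quaternary carbons would have to be made by alkylations on the cage periphery, the seven-membered ring then annulated across C5 and C10, and C6 and C7 created last on a tether with no control other than the cage shape. The C10 configuration from ketene capture is not controlled, and A5 itself needs a bicyclic ketone and a diazo transfer.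
- Comparison: the chosen route accepts the risk of a late intramolecular alkylation, and in return the substrate for ring closure already carries every carbon and both bridge stereocentres, so the path from ring formation to 36 is much shorter.

Key step: step 9

**Remarks on the chemistry (assumptions).**
- The enantiomer of the carbene precursor in step 9 is the one that gives the (R)-enolate 18, which corresponds to the (S) series of the simple adduct 3-methyl-3-vinylcyclohexanone. The sense of induction is to be confirmed on that simple adduct before 16 is committed.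
- The C3 configuration of 26 is left open; the centre becomes planar again in step 15.
- Atom numbers C1–C11 are those of the target throughout.

## Route

**Step 1**
Reactants: 1 3-ethoxycyclohex-2-en-1-one; 2 vinylmagnesium bromide
Product: 4 3-vinylcyclohex-2-en-1-one, via bromomagnesium 3-ethoxy-1-vinylcyclohex-2-en-1-olate 3 (not isolated)
Conditions: THF, 0 °C; then 1 M HCl, 0 °C → rt; used promptly, kept cold
Reagents that add atoms: none
Why: 1,2-Addition of the Grignard reagent to the vinylogous ester and acid hydrolysis of the resulting enol ether carbinol transposes the carbonyl (Stork–Danheiser sequence); no stereocentre remains.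

**Step 2**
Reactants: 5 (S)-4-benzyl-3-propanoyloxazolidin-2-one; 6 acrolein
Product: 8 (S)-4-benzyl-3-[(2S,3R)-3-hydroxy-2-methylpent-4-enoyl]oxazolidin-2-one, via dibutylboron (Z)-enolate 7 (not isolated)
Conditions: Bu2BOTf, iPr2NEt, CH2Cl2, 0 °C; 6, −78 → 0 °C; then H2O2, MeOH, pH 7 buffer
Reagents that add atoms: none
Why: Evans syn aldol: the (Z)-boron enolate reacts through a closed chair transition state on the face away from the benzyl group of the auxiliary, which fixes the carbinol carbon (future C7) as R; the C2 centre is erased in step 4.

**Step 3**
Reactants: 8 (S)-4-benzyl-3-[(2S,3R)-3-hydroxy-2-methylpent-4-enoyl]oxazolidin-2-one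
Product: 9 methyl (2S,3R)-3-hydroxy-2-methylpent-4-enoate
Conditions: NaOMe, MeOH, −10 °C; NH4Cl aq
Reagents that add atoms: sodium methoxide [Na+].[O-]C
Why: Transesterification: methoxide attacks the exocyclic imide carbonyl and releases the auxiliary; low temperature keeps retro-aldol cleavage away and the carbinol centre is untouched.

**Step 4**
Reactants: 9 methyl (2S,3R)-3-hydroxy-2-methylpent-4-enoate; 10 benzyl chloromethyl ether
Product: 12 methyl (2R,3R)-2-[(benzyloxy)methyl]-3-hydroxy-2-methylpent-4-enoate, via dilithium ester enolate alkoxide 11 (not isolated)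
Conditions: LiN(iPr)2 (2.3 equiv), THF, −78 → −20 °C; then 10, DMPU, −78 → −10 °C
Reagents that add atoms: none
Why: Fráter–Seebach alkylation: in the lithium-chelated dianion the electrophile enters anti to the alkoxide carbon substituent pattern, irrespective of the α-substituent, so the new carbon (future C5) ends anti and the methyl syn to the C7 oxygen. This sets the quaternary centre C6 relative to C7.

**Step 5**
Reactants: 12 methyl (2R,3R)-2-[(benzyloxy)methyl]-3-hydroxy-2-methylpent-4-enoate
Product: 13 (2R,3R)-2-[(benzyloxy)methyl]-2-methylpent-4-ene-1,3-diol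
Conditions: LiAlH4, THF, 0 °C → rt
Reagents that add atoms: none
Why: Hydride reduction of the neopentyl ester to the primary alcohol, which becomes the C6 CH2O arm; no stereocentre is touched.

**Step 6**
Reactants: 13 (2R,3R)-2-[(benzyloxy)methyl]-2-methylpent-4-ene-1,3-diol
Product: 14 (4R,5S)-5-[(benzyloxy)methyl]-2,2,5-trimethyl-4-vinyl-1,3-dioxane
Conditions: 2,2-dimethoxypropane, PPTS (cat.), CH2Cl2, rt
Reagents that add atoms: 2,2-dimethoxypropane COC(C)(C)OC
Why: Acid-catalysed transacetalisation of the 1,3-diol to the six-membered acetonide, with the vinyl group equatorial and cis to the C5 methyl; one group now protects O7 and the CH2O arm.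

**Step 7**
Reactants: 14 (4R,5S)-5-[(benzyloxy)methyl]-2,2,5-trimethyl-4-vinyl-1,3-dioxane
Product: 15 [(4R,5S)-2,2,5-trimethyl-4-vinyl-1,3-dioxan-5-yl]methanol
Conditions: lithium 4,4'-di-tert-butylbiphenylide (preformed in THF), THF, −78 °C, titrated to a persistent green colour; NH4Cl aq
Reagents that add atoms: none
Why: Reductive debenzylation by single-electron transfer: at −78 °C the benzylic C–O bond is cleaved much faster than the allylic acetal C–O bond, and the isolated alkene, which rules out hydrogenolysis, is not reduced.

**Step 8**
Reactants: 15 [(4R,5S)-2,2,5-trimethyl-4-vinyl-1,3-dioxan-5-yl]methanol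
Product: 16 (4R,5S)-2,2,5-trimethyl-4-vinyl-1,3-dioxane-5-carbaldehyde
Conditions: Dess–Martin periodinane, NaHCO3, CH2Cl2, 0 °C → rt
Reagents that add atoms: none
Why: Dess–Martin oxidation of the neopentyl alcohol; the aldehyde has no α-hydrogen, so it can neither epimerise nor eliminate the β-oxygen.

**Step 9**
Reactants: 4 3-vinylcyclohex-2-en-1-one; 17 methylmagnesium bromide; 16 (4R,5S)-2,2,5-trimethyl-4-vinyl-1,3-dioxane-5-carbaldehyde
Product: 19 (2R,3R)-2-{(S)-hydroxy[(4R,5R)-2,2,5-trimethyl-4-vinyl-1,3-dioxan-5-yl]methyl}-3-methyl-3-vinylcyclohexan-1-one, via bromomagnesium (R)-3-methyl-3-vinylcyclohex-1-en-1-olate 18 (not isolated)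
Conditions: Cu(OTf)2 (5 mol %), 1-(1-hydroxy-4-methylpentan-2-yl)-3-mesityl-4,5-dihydroimidazolium hexafluorophosphate (single enantiomer, 7 mol %), 17 (1.4 equiv), 4 (1.5 equiv, slow addition), Et2O, −30 °C; then 16 (1.0 equiv), −78 → −40 °C; NH4Cl aq at low temperature
Reagents that add atoms: none
Why: The Grignard reagent converts Cu(OTf)2 and the imidazolinium salt into a monovalent copper–carbene methyl complex, which binds the ring double bond of 4, bonds to C10 and collapses by reductive elimination to magnesium enolate 18; with the strongly donating carbene ligand this collapse is expected to outrun migration of copper to the vinyl terminus, which keeps the addition 1,4 and not 1,6. The closest known reaction type is the copper–carbene catalysed asymmetric 1,4-addition of Grignard reagents to 3-alkenylcyclohexenones with aldol capture of the magnesium enolate. No ring is closed in this step. C10 is set by the chiral carbene ligand, which selects the enone face. C4 is set when 16 attacks the enolate face anti to the pseudo-axial methyl group, so that the planar vinyl group and not the methyl group is the gauche neighbour of the incoming carbon; C5 then ends cis to C9 and trans to the methyl. C5 is set by the closed chair transition state of the ring (E)-enolate with magnesium bridging both oxygens and the dioxanyl residue equatorial, which gives the anti aldol, the (S)-carbinol whose displacement with inversion in step 18 gives 5S. The step needs four selectivities: 1,4 over 1,6 (ligand), enone face (ligand), enolate face (methyl against vinyl at C10, the weakest of the four) and anti over syn (the syn chair would push the dioxane over the cyclohexene ring). Aldehyde 16 has no α-hydrogen, so it cannot quench the enolate, and as a single enantiomer it turns the minor enantiomer of 18 into a separable diastereomer.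

**Step 10**
Reactants: 19 (2R,3R)-2-{(S)-hydroxy[(4R,5R)-2,2,5-trimethyl-4-vinyl-1,3-dioxan-5-yl]methyl}-3-methyl-3-vinylcyclohexan-1-one
Product: 20 (2R,3R)-3-methyl-2-{(S)-(triethylsilyloxy)[(4R,5S)-2,2,5-trimethyl-4-vinyl-1,3-dioxan-5-yl]methyl}-3-vinylcyclohexan-1-one
Conditions: Et3SiOTf, 2,6-lutidine, CH2Cl2, −78 → 0 °C
Reagents that add atoms: triethylsilyl trifluoromethanesulfonate CC[Si](CC)(CC)OS(=O)(=O)C(F)(F)F
Why: Silylation of the hindered aldol hydroxyl with a silyl triflate and a non-nucleophilic base; it blocks retro-aldol cleavage and keeps O5 out of the later enolate and chromium steps.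

**Step 11**
Reactants: 20 (2R,3R)-3-methyl-2-{(S)-(triethylsilyloxy)[(4R,5S)-2,2,5-trimethyl-4-vinyl-1,3-dioxan-5-yl]methyl}-3-vinylcyclohexan-1-one
Product: 21 cis-fused cycloheptene ketone (C3 ketone; C8=C9; C5 OSiEt3; acetonide on O7 and the C6 CH2O arm)
Conditions: second-generation Grubbs catalyst RuCl2(=CHPh)(PCy3)(H2IMes) (5–10 mol %), toluene (0.005 M), 80 °C, argon sparge
Reagents that add atoms: none
Why: Ring-closing olefin metathesis to the seven-membered ring; the two vinyl groups are cis on the cyclohexanone and held close by the substituents on C6 and C10, and the dioxane carries the vinyl and the chain trans-diequatorial, so a trans-fused acetonide results without strain.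

**Step 12**
Reactants: 21 cis-fused cycloheptene ketone
Product: 22 cis-fused saturated bicyclic ketone (C3 ketone; C5 OSiEt3; acetonide)
Conditions: H2 (1 atm), Pd on carbon, EtOAc, rt
Reagents that add atoms: none
Why: Catalytic hydrogenation of the cis-disubstituted ring alkene; no benzyl group is left to be lost and no stereocentre is created.

**Step 13**
Reactants: 22 cis-fused saturated bicyclic ketone
Product: 24 bicyclic enone (C3 ketone; C1=C2; C5 OSiEt3; acetonide), via trimethylsilyl enol ether 23 (not isolated)
Conditions: LiN(iPr)2, Me3SiCl, THF, −78 °C; then Pd(OAc)2, MeCN, rt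
Reagents that add atoms: none
Why: Saegusa–Ito oxidation: kinetic deprotonation takes the C2 methylene and not the hindered C4 methine, and the palladium enolate loses the C1 hydrogen by β-hydride elimination.

**Step 14**
Reactants: 24 bicyclic enone (C3 ketone; C1=C2); 25 methyllithium
Product: 26 tertiary allylic alcohol (C3 OH and CH3; C1=C2; C5 OSiEt3; acetonide)
Conditions: 25, CeCl3, THF, −78 °C
Reagents that add atoms: none
Why: 1,2-Addition of the organocerium reagent to the hindered enone carbonyl; cerium suppresses enolisation at C4 and conjugate addition.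

**Step 15**
Reactants: 26 tertiary allylic alcohol
Product: 27 transposed enone (C1 ketone; C2=C3 with the C3 methyl; C5 OSiEt3; acetonide)
Conditions: pyridinium chlorochromate [C5H5NH][CrO3Cl], 4 Å molecular sieves, CH2Cl2, rt
Reagents that add atoms: pyridinium chlorochromate [O-][Cr](=O)(=O)Cl.c1cc[nH+]cc1
Why: Oxidative 1,3-transposition of a tertiary allylic alcohol (Dauben type): the chromate ester undergoes a [3,3] shift to C1 and is oxidised there, which moves the carbonyl from C3 to C1 and leaves the methyl on C3.

**Step 16**
Reactants: 27 transposed enone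
Product: 28 C5 alcohol (C1 ketone; C2=C3; acetonide)
Conditions: HF·pyridine, pyridine, THF, 0 °C
Reagents that add atoms: none
Why: Fluoride cleavage of the triethylsilyl ether under buffered conditions that leave the acetonide and the enone alone.

**Step 17**
Reactants: 28 C5 alcohol
Product: 29 C5 methanesulfonate (C1 ketone; C2=C3; acetonide)
Conditions: MeSO2Cl, Et3N, CH2Cl2, −20 → 0 °C
Reagents that add atoms: methanesulfonyl chloride CS(=O)(=O)Cl
Why: Mesylation through sulfene, which reaches hindered alcohols and retains the C5 configuration. It is done only now because the sulfonate is no longer β to a ketone.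

**Step 18**
Reactants: 29 C5 methanesulfonate
Product: 31 (4R,5S,6S,7R,10R,11R)-tricyclic enone acetonide (longipin-2-en-1-one skeleton; acetonide on O7 and the C6 CH2O arm), via lithium cross-conjugated enolate 30 (not isolated)
Conditions: LiN(iPr)2 (1.05 equiv), THF, −78 °C; then DMPU, −78 → 0 °C
Reagents that add atoms: none
Why: Intramolecular enolate alkylation (4-exo-tet), the known way to bicyclo[3.1.1]heptanones: kinetic deprotonation at the α' carbon C11 gives 30, whose π lobe faces the axial C5 and displaces the mesylate with inversion to give 5S. The C11 configuration is dictated by the bicyclic frame, and O-alkylation is geometrically out of reach.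

**Step 19**
Reactants: 31 tricyclic enone acetonide
Product: 32 (4R,5S,6S,7R,10R,11R)-tricyclic diol (C7 OH; CH2OH on C6; longipin-2-en-1-one skeleton)
Conditions: AcOH/H2O (4:1), 40 °C
Reagents that add atoms: none
Why: Mild acid hydrolysis of the acetonide; the verbenone-like enone and cyclobutane tolerate dilute acetic acid.

**Step 20**
Reactants: 32 tricyclic diol; 33 angelic acid [(Z)-2-methylbut-2-enoic acid]
Product: 35 (4R,5S,6S,7R,10R,11R)-tricyclic mono-angelate (angelate on the C6 CH2O arm; free C7 OH), via angelic 2,4,6-trichlorobenzoic anhydride 34 (not isolated)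
Conditions: 33, 2,4,6-trichlorobenzoyl chloride, Et3N, toluene, rt; then 32, toluene, 75 °C, no nucleophilic catalyst
Reagents that add atoms: none
Why: Yamaguchi-type mixed-anhydride esterification; leaving out a nucleophilic catalyst avoids the addition–elimination path that turns the (Z) acyl group into the (E) isomer, and the primary hydroxyl should react ahead of the C7 hydroxyl, which is secondary and flanked by the quaternary C6.

**Step 21**
Reactants: 35 tricyclic mono-angelate
Product: 36 target (CNP0374220.1)
Conditions: Ac2O, pyridine, DMAP (cat.), CH2Cl2, 0 °C → rt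
Reagents that add atoms: acetic anhydride CC(=O)OC(C)=O
Why: Acetylation of the remaining secondary hydroxyl with retention at C7; excess anhydride at low temperature acylates faster than the angelate can migrate.

## Compound list

1 | 3-ethoxycyclohex-2-en-1-one | CCOC1=CC(=O)CCC1 | starting material
2 | vinylmagnesium bromide | C=C[Mg]Br | starting material
3 | bromomagnesium 3-ethoxy-1-vinylcyclohex-2-en-1-olate (racemic) | CCOC1=CC(O[Mg]Br)(C=C)CCC1 | intermediate (not isolated)
4 | 3-vinylcyclohex-2-en-1-one | C=CC1=CC(=O)CCC1 | intermediate
5 | (S)-4-benzyl-3-propanoyloxazolidin-2-one | CCC(=O)N1C(=O)OC[C@@H]1Cc1ccccc1 | starting material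
6 | acrolein (prop-2-enal) | C=CC=O | starting material
7 | dibutylboron (Z)-enolate of 5 | C/C=C(\OB(CCCC)CCCC)N1C(=O)OC[C@@H]1Cc1ccccc1 | intermediate (not isolated)
8 | (S)-4-benzyl-3-[(2S,3R)-3-hydroxy-2-methylpent-4-enoyl]oxazolidin-2-one | O=C(N1C(=O)OC[C@@H]1Cc1ccccc1)[C@@H](C)[C@H](O)C=C | intermediate
9 | methyl (2S,3R)-3-hydroxy-2-methylpent-4-enoate | COC(=O)[C@@H](C)[C@H](O)C=C | intermediate
10 | benzyl chloromethyl ether | ClCOCc1ccccc1 | starting material
11 | dilithium ester enolate alkoxide of 9 (chelated dianion, 3R) | [Li]O/C(OC)=C(/C)[C@H](O[Li])C=C | intermediate (not isolated)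
12 | methyl (2R,3R)-2-[(benzyloxy)methyl]-3-hydroxy-2-methylpent-4-enoate | COC(=O)[C@](C)(COCc1ccccc1)[C@H](O)C=C | intermediate
13 | (2R,3R)-2-[(benzyloxy)methyl]-2-methylpent-4-ene-1,3-diol | OC[C@](C)(COCc1ccccc1)[C@H](O)C=C | intermediate
14 | (4R,5S)-5-[(benzyloxy)methyl]-2,2,5-trimethyl-4-vinyl-1,3-dioxane | C=C[C@H]1OC(C)(C)OC[C@]1(C)COCc1ccccc1 | intermediate
15 | [(4R,5S)-2,2,5-trimethyl-4-vinyl-1,3-dioxan-5-yl]methanol | C=C[C@H]1OC(C)(C)OC[C@]1(C)CO | intermediate
16 | (4R,5S)-2,2,5-trimethyl-4-vinyl-1,3-dioxane-5-carbaldehyde | C=C[C@H]1OC(C)(C)OC[C@]1(C)C=O | intermediate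
17 | methylmagnesium bromide | C[Mg]Br | starting material
18 | bromomagnesium (R)-3-methyl-3-vinylcyclohex-1-en-1-olate | Br[Mg]OC1=C[C@@](C)(C=C)CCC1 | intermediate (not isolated)
19 | (2R,3R)-2-{(S)-hydroxy[(4R,5R)-2,2,5-trimethyl-4-vinyl-1,3-dioxan-5-yl]methyl}-3-methyl-3-vinylcyclohexan-1-one | C=C[C@H]1OC(C)(C)OC[C@]1(C)[C@@H](O)[C@@H]2C(=O)CCC[C@]2(C)C=C | intermediate
20 | (2R,3R)-3-methyl-2-{(S)-(triethylsilyloxy)[(4R,5S)-2,2,5-trimethyl-4-vinyl-1,3-dioxan-5-yl]methyl}-3-vinylcyclohexan-1-one | C=C[C@H]1OC(C)(C)OC[C@]1(C)[C@@H](O[Si](CC)(CC)CC)[C@@H]2C(=O)CCC[C@]2(C)C=C | intermediate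
21 | cis-fused cycloheptene ketone: bicyclo[5.4.0]undecene made of C1–C11, C3 ketone, C8=C9, C5 OSiEt3, C6 and C10 methyls, acetonide across O7 and the C6 CH2O arm; centres C4, C5, C6, C7, C10 as in 20 | CC1(C)OC[C@@]2(C)[C@H](O1)/C=C\[C@@]3(C)CCCC(=O)[C@H]3[C@@H]2O[Si](CC)(CC)CC | intermediate
22 | cis-fused saturated bicyclic ketone: as 21 with C8–C9 saturated | CC1(C)OC[C@@]2(C)[C@H](O1)CC[C@@]3(C)CCCC(=O)[C@H]3[C@@H]2O[Si](CC)(CC)CC | intermediate
23 | trimethylsilyl enol ether of 22 (C3 OSiMe3, C2=C3) | CC1(C)OC[C@@]2(C)[C@H](O1)CC[C@@]3(C)CCC=C(O[Si](C)(C)C)[C@H]3[C@@H]2O[Si](CC)(CC)CC | intermediate (not isolated)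
24 | bicyclic enone: as 22 with C1=C2 conjugated to the C3 ketone | CC1(C)OC[C@@]2(C)[C@H](O1)CC[C@@]3(C)CC=CC(=O)[C@H]3[C@@H]2O[Si](CC)(CC)CC | intermediate
25 | methyllithium | [Li]C | starting material
26 | tertiary allylic alcohol: as 24 with C3 bearing OH and CH3 (C3 configuration open), C1=C2 | CC1(C)OC[C@@]2(C)[C@H](O1)CC[C@@]3(C)CC=CC(C)(O)[C@H]3[C@@H]2O[Si](CC)(CC)CC | intermediate
27 | transposed enone: C1 ketone, C2=C3 with the C3 methyl, C5 OSiEt3, acetonide; centres C4, C5, C6, C7, C10 as in 20 | CC1(C)OC[C@@]2(C)[C@H](O1)CC[C@@]3(C)CC(=O)C=C(C)[C@H]3[C@@H]2O[Si](CC)(CC)CC | intermediate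
28 | C5 alcohol: as 27 with free C5 OH | CC1(C)OC[C@@]2(C)[C@H](O1)CC[C@@]3(C)CC(=O)C=C(C)[C@H]3[C@@H]2O | intermediate
29 | C5 methanesulfonate: as 28 with C5 OSO2CH3 | CC1(C)OC[C@@]2(C)[C@H](O1)CC[C@@]3(C)CC(=O)C=C(C)[C@H]3[C@@H]2OS(C)(=O)=O | intermediate
30 | lithium cross-conjugated enolate of 29 (C1 OLi, C1=C11, C2=C3) | CC1(C)OC[C@@]2(C)[C@H](O1)CC[C@@]3(C)C=C(O[Li])C=C(C)[C@H]3[C@@H]2OS(C)(=O)=O | intermediate (not isolated)
31 | (4R,5S,6S,7R,10R,11R)-tricyclic enone acetonide: longipin-2-en-1-one skeleton, acetonide across O7 and the C6 CH2O arm | CC1(C)OC[C@@]2(C)[C@H](O1)CC[C@@]3(C)[C@@H]4C(=O)C=C(C)[C@H]3[C@H]24 | intermediate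
32 | (4R,5S,6S,7R,10R,11R)-tricyclic diol: longipin-2-en-1-one skeleton with C7 OH and CH2OH on C6 | OC[C@@]1(C)[C@H](O)CC[C@@]2(C)[C@@H]3C(=O)C=C(C)[C@H]2[C@H]13 | intermediate
33 | angelic acid, (Z)-2-methylbut-2-enoic acid | C/C=C(/C)C(=O)O | starting material
34 | angelic 2,4,6-trichlorobenzoic anhydride | C/C=C(/C)C(=O)OC(=O)c1c(Cl)cc(Cl)cc1Cl | intermediate (not isolated)
35 | (4R,5S,6S,7R,10R,11R)-tricyclic mono-angelate: angelate on the C6 CH2O arm, free C7 OH | C/C=C(/C)C(=O)OC[C@@]1(C)[C@H](O)CC[C@@]2(C)[C@@H]3C(=O)C=C(C)[C@H]2[C@H]13 | intermediate
36 | CNP0374220.1, (4R,5S,6S,7R,10R,11R)-7-acetoxy-6-(angeloyloxymethyl)longipin-2-en-1-one | C/C=C(/C)C(=O)OC[C@]1(C)[C@@H]2[C@H]3C(=O)C=C(C)[C@@H]2[C@@]3(C)CC[C@H]1OC(C)=O | target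

## Step count and least certain steps

Total: 21 steps. Longest linear sequence: 20 steps (5 and 6 to 36, steps 2–21); dienone 4 is made in one step on a side branch.

**Step 9 (key step).** Three things may fail together.
- Methyl may add at the unsubstituted vinyl terminus (1,6) and not at C10.
- The enolate face may be chosen poorly, because methyl and vinyl on C10 differ little and the two half-chairs of 18 interconvert.
- The aldol may be slow or reverse, because the new C4–C5 bond lies between two fully substituted carbons (C10 and C6).

Fallback, from 1 and back at 20: the vinyl group is replaced by a rod-shaped alkynyl group, which is clearly smaller than methyl as the gauche neighbour of the incoming aldehyde and has no free terminus. Lithium (trimethylsilyl)acetylide adds to 1 to give lithium 3-ethoxy-1-[(trimethylsilyl)ethynyl]cyclohex-2-en-1-olate F1, which aqueous acid turns into 3-[(trimethylsilyl)ethynyl]cyclohex-2-en-1-one F2. The same copper–carbene addition of 17 gives bromomagnesium (S)-3-methyl-3-[(trimethylsilyl)ethynyl]cyclohex-1-en-1-olate F3, and capture by 16 gives the alkynyl aldol F4. Silylation as in step 10 gives the triethylsilyl ether F5, AgNO3-mediated protodesilylation in aqueous acetone gives the terminal alkyne F6, and semihydrogenation over Pd on CaCO3 poisoned with Pb(OAc)2 (Lindlar catalyst) returns to 20.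

**Step 18.** The backside displacement at C5, which is secondary and flanked by the quaternary C6, may be slow enough that proton transfer gives the extended dienolate (through the C4 hydrogen or the C3 methyl), followed by loss of the sulfonate by elimination. Fallback, from 27 and back at 31: the ring is closed on a saturated ketone, where no vinylogous deprotonation exists and equilibrating base can be used. Hydrogenation of 27 (H2, Pd on carbon) gives the saturated ketone F7 (C3 epimers). HF·pyridine gives the alcohol F8 and MeSO2Cl with Et3N gives the mesylate F9. KOtBu in tBuOH/THF closes the cyclobutane to the saturated tricyclic ketone F10. LiN(iPr)2 with Me3SiCl gives the silyl enol ether F11 toward C2, and Pd(OAc)2 re-forms the C2=C3 double bond to give 31.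

**Step 15.** The hindered tertiary allylic alcohol may ionise and dehydrate to a diene instead of passing through the chromate [3,3] shift, and the acidic oxidant may strip the silyl ether and then oxidise C5. Fallback, from 22 and back at 27: the methyl is introduced by cross-coupling and the oxygen by allylic oxidation. Kinetic deprotonation of 22 with LiN(iPr)2 and capture with N-phenylbis(trifluoromethanesulfonimide) gives the enol triflate F12. Fe(acac)3-catalysed coupling with 17 gives the C2=C3 methyl alkene F13. Allylic oxidation of the ring methylene C1 with CrO3 and 3,5-dimethylpyrazole gives 27.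

**Step 20.** Acylation may also occur at O7, and the forcing conditions may isomerise the (Z) acyl group to the (E) form. Fallback, from 32 and back at 36: the order of the two esters is reversed so that only one hydroxyl is free when the angelate goes on. tBuMe2SiCl with imidazole silylates the primary hydroxyl selectively to give the silyl ether F14. Ac2O with DMAP gives the C7 acetate F15. HF·pyridine gives the primary alcohol F16, and esterification of F16 with mixed anhydride 34 under the conditions of step 20 gives 36 directly.

## Further compounds

F1 | step 9 | lithium 3-ethoxy-1-[(trimethylsilyl)ethynyl]cyclohex-2-en-1-olate (racemic) | CCOC1=CC(O[Li])(C#C[Si](C)(C)C)CCC1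
F2 | step 9 | 3-[(trimethylsilyl)ethynyl]cyclohex-2-en-1-one | C[Si](C)(C)C#CC1=CC(=O)CCC1
F3 | step 9 | bromomagnesium 3-methyl-3-[(trimethylsilyl)ethynyl]cyclohex-1-en-1-olate (same spatial arrangement at C10 as 18) | Br[Mg]OC1=C[C@@](C)(C#C[Si](C)(C)C)CCC1
F4 | step 9 | alkynyl aldol: 19 with C≡C–SiMe3 in place of the C10 vinyl group | C=C[C@H]1OC(C)(C)OC[C@]1(C)[C@@H](O)[C@@H]2C(=O)CCC[C@]2(C)C#C[Si](C)(C)C
F5 | step 9 | triethylsilyl ether of F4 | C=C[C@H]1OC(C)(C)OC[C@]1(C)[C@@H](O[Si](CC)(CC)CC)[C@@H]2C(=O)CCC[C@]2(C)C#C[Si](C)(C)C
F6 | step 9 | terminal alkyne: 20 with ethynyl in place of the C10 vinyl group | C=C[C@H]1OC(C)(C)OC[C@]1(C)[C@@H](O[Si](CC)(CC)CC)[C@@H]2C(=O)CCC[C@]2(C)C#C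
F7 | step 18 | saturated ketone: 27 with C2–C3 saturated (C3 configuration open) | CC1(C)OC[C@@]2(C)[C@H](O1)CC[C@@]3(C)CC(=O)CC(C)[C@H]3[C@@H]2O[Si](CC)(CC)CC
F8 | step 18 | C5 alcohol of F7 | CC1(C)OC[C@@]2(C)[C@H](O1)CC[C@@]3(C)CC(=O)CC(C)[C@H]3[C@@H]2O
F9 | step 18 | C5 methanesulfonate of F8 | CC1(C)OC[C@@]2(C)[C@H](O1)CC[C@@]3(C)CC(=O)CC(C)[C@H]3[C@@H]2OS(C)(=O)=O
F10 | step 18 | saturated tricyclic ketone: 31 with C2–C3 saturated (C3 configuration open) | CC1(C)OC[C@@]2(C)[C@H](O1)CC[C@@]3(C)[C@@H]4C(=O)CC(C)[C@H]3[C@H]24
F11 | step 18 | trimethylsilyl enol ether of F10 (C1 OSiMe3, C1=C2) | CC1(C)OC[C@@]2(C)[C@H](O1)CC[C@@]3(C)[C@@H]4C(O[Si](C)(C)C)=CC(C)[C@H]3[C@H]24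
F12 | step 15 | enol triflate of 22 (C3 OSO2CF3, C2=C3) | CC1(C)OC[C@@]2(C)[C@H](O1)CC[C@@]3(C)CCC=C(OS(=O)(=O)C(F)(F)F)[C@H]3[C@@H]2O[Si](CC)(CC)CC
F13 | step 15 | methyl alkene: 27 with CH2 in place of the C1 carbonyl | CC1(C)OC[C@@]2(C)[C@H](O1)CC[C@@]3(C)CCC=C(C)[C@H]3[C@@H]2O[Si](CC)(CC)CC
F14 | step 20 | primary tert-butyldimethylsilyl ether of 32 (free C7 OH) | CC(C)(C)[Si](C)(C)OC[C@@]1(C)[C@H](O)CC[C@@]2(C)[C@@H]3C(=O)C=C(C)[C@H]2[C@H]13
F15 | step 20 | C7 acetate of F14 | CC(C)(C)[Si](C)(C)OC[C@@]1(C)[C@H](OC(C)=O)CC[C@@]2(C)[C@@H]3C(=O)C=C(C)[C@H]2[C@H]13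
F16 | step 20 | 7-acetoxy primary alcohol: 36 without the angeloyl group | OC[C@@]1(C)[C@H](OC(C)=O)CC[C@@]2(C)[C@@H]3C(=O)C=C(C)[C@H]2[C@H]13
A1 | alternative 1 | tricyclic epoxy alcohol: C5 bonded to the carbinol carbon C7 of a six-membered ring, 2-methyloxiran-2-yl (C6) on C7; one C7 epimer drawn, this centre is lost in the step | C[C@@]1(CO1)[C@]4(O)[C@@H]2[C@H]3C(=O)C=C(C)[C@@H]2[C@@]3(C)CC4
A2 | alternative 1 | 6-hydroxymethyl-longipin-2-ene-1,7-dione | OC[C@]1(C)[C@@H]2[C@H]3C(=O)C=C(C)[C@@H]2[C@@]3(C)CCC1=O
A3 | alternative 2 | 4-(1-methyl-4-oxocyclohexa-2,5-dien-1-yl)butanal (achiral) | O=CCCCC1(C)C=CC(=O)C=C1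
A4 | alternative 2 | cis-fused methyl-substituted hexahydronaphthalenedione (enedione; future C3 ketone next to the fusion CH, future C10 methyl on the other fusion carbon) | O=C1C[C@@H]2C(=O)CCC[C@]2(C)C=C1
A5 | alternative 3 | 8-[(benzyloxy)methyl]-6-diazo-2-methylbicyclo[3.2.1]oct-2-en-7-one | c1ccccc1COC[C@@H]2[C@H]3CC=C(C)[C@@H]2C(=O)C3=[N+]=[N-]
A6 | alternative 3 | methyl 7-[(benzyloxy)methyl]-2-methylbicyclo[3.1.1]hept-2-ene-6-carboxylate | c1ccccc1COC[C@@H]2[C@H]3CC=C(C)[C@@H]2[C@H]3C(=O)OC
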